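**Retrosynthetic overview**

- Target 15 comes from 14 by hydroxyl-directed dibromination at C3' and C5', and 14 from the symmetric resorcinol 13 by mono-O-methylation. Ring A is carried in intact, with its bromines, from 3,5-dibromosalicylaldehyde.
- Ring B is the only ring formed. The route rests on its oxygen pattern: oxygens on the three contiguous carbons C2' (OH), C1' (OAr) and C6' (OMe), none on C3' to C5'. Resorcinol 13 is therefore the aromatic tautomer of ene-dione 12, the oxidised form of hydroxycyclohexenone 11.
- 11 comes from the acyclic dienone 10 by ring-closing metathesis that forms C3'=C4', the bond opposite the ether carbon C1'.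
- 10 comes from allylmagnesium bromide and Weinreb amide 8, 8 from the aldol of aryloxyacetamide 6 with acrolein, 6 from phenol 4 and chloroacetamide 5, and 4 from aldehyde 1 by O-methylation and Baeyer–Villiger oxidation.

Key step: step 6

Assumption: the target has no stereocentre. Compounds 8, 10 and 11 are carried as racemic diastereomer mixtures, because both of their stereocentres are erased on aromatisation in step 7.

**Route**

Step 1
Reactants: 1 3,5-dibromosalicylaldehyde
Product: 2 3,5-dibromo-2-methoxybenzaldehyde
Conditions: MeI (1.5 equiv), K2CO3 (2 equiv), DMF, 23 °C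
Reagents that add atoms: iodomethane, CI
Why: Williamson O-methylation of the acidic phenoxide by SN2 attack on iodomethane should proceed cleanly, the aldehyde and aryl bromides being inert to carbonate.

Step 2
Reactants: 2 3,5-dibromo-2-methoxybenzaldehyde
Product: 4 3,5-dibromo-2-methoxyphenol, via aryl formate 3 (not isolated)
Conditions: mCPBA (1.5 equiv), CH2Cl2, 40 °C; aq. Na2SO3/NaHCO3 wash; then Et3N (cat.), MeOH, 23 °C
Reagents that add atoms: 3-chloroperoxybenzoic acid (mCPBA), OOC(=O)c1cccc(Cl)c1
Why: Baeyer–Villiger (Dakin-type) oxidation, in which the ortho-methoxy group promotes aryl over hydride migration, should give the aryl formate, and amine-catalysed methanolysis of this activated ester frees the phenol.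

Step 3
Reactants: 4 3,5-dibromo-2-methoxyphenol; 5 2-chloro-N-methoxy-N-methylacetamide
Product: 6 2-(3,5-dibromo-2-methoxyphenoxy)-N-methoxy-N-methylacetamide
Conditions: K2CO3 (2 equiv), KI (0.1 equiv), DMF, 60 °C
Reagents that add atoms: none
Why: Williamson ether synthesis by SN2 displacement at the activated α-chloro amide (iodide-catalysed) forms the diaryl-ether oxygen's second bond as a simple alkyl aryl ether, with the Weinreb amide untouched.

Step 4
Reactants: 6 2-(3,5-dibromo-2-methoxyphenoxy)-N-methoxy-N-methylacetamide; 7 acrolein
Product: 8 2-(3,5-dibromo-2-methoxyphenoxy)-3-hydroxy-N-methoxy-N-methylpent-4-enamide (racemic diastereomer mixture)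
Conditions: LiN(SiMe3)2 (1.1 equiv), THF, −78 °C; 7 (1.5 equiv), −78 °C; AcOH quench at −78 °C
Reagents that add atoms: none
Why: Aldol addition of the lithium enolate of the α-aryloxy Weinreb amide to the aldehyde carbon of acrolein (kinetic 1,2-addition at −78 °C) should give the β-hydroxy amide; the two new stereocentres (C2, C3) are deliberately left uncontrolled because both vanish in step 7.

Step 5
Reactants: 8 2-(3,5-dibromo-2-methoxyphenoxy)-3-hydroxy-N-methoxy-N-methylpent-4-enamide; 9 allylmagnesium bromide
Product: 10 4-(3,5-dibromo-2-methoxyphenoxy)-3-hydroxyocta-1,7-dien-5-one (racemic diastereomer mixture)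
Conditions: 9 (3 equiv), THF, −78 °C; aq. NH4Cl at −78 °C
Reagents that add atoms: none
Why: Weinreb ketone synthesis, in which one equivalent of Grignard reagent deprotonates the hydroxyl and a second adds to give a chelated tetrahedral intermediate that resists over-addition; the cold neutral quench should release the β,γ-unsaturated ketone without conjugation.

Step 6
Reactants: 10 4-(3,5-dibromo-2-methoxyphenoxy)-3-hydroxyocta-1,7-dien-5-one
Product: 11 6-(3,5-dibromo-2-methoxyphenoxy)-5-hydroxycyclohex-3-en-1-one (racemic diastereomer mixture)
Conditions: second-generation Grubbs catalyst (H2IMes)(PCy3)Cl2Ru=CHPh (5 mol%), 1,4-benzoquinone (10 mol%), CH2Cl2 (0.005 M), 40 °C; short Florisil filtration, used at once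
Reagents that add atoms: none
Why: The ruthenium benzylidene exchanges onto a terminal alkene of 10 (most readily the vinyl carbinol end, whose allylic hydroxyl assists initiation), the new alkylidene adds to the other terminal alkene by [2+2] cycloaddition, and cycloreversion of the ruthenacyclobutane expels ethene and returns the methylidene carrier. The closest known reaction type is ring-closing metathesis of octa-1,7-dienes bearing ketone and free hydroxyl groups to cyclohexenes, including dienones whose cyclohexenone products are taken on to phenols. Ring B closes as a six-membered carbocycle by formation of the C3'=C4' double bond between the internal alkene carbons C2 and C7 of the chain, the ring enforcing the cis alkene. No stereocentre is formed, and the two existing ones (carbinol and aryloxy carbons) are untouched and later erased, so the mixture is used as such. The step needs cyclisation to outrun oligomerisation, alkene migration and β-elimination of the hydroxyl: high dilution and the favoured six-ring closure serve the first, 1,4-benzoquinone intercepts the ruthenium hydrides responsible for migration, and the neutral, base-free medium leaves the β-hydroxy ketone, aryl bromides and methyl ether intact.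

Step 7
Reactants: 11 6-(3,5-dibromo-2-methoxyphenoxy)-5-hydroxycyclohex-3-en-1-one
Product: 13 2-(3,5-dibromo-2-methoxyphenoxy)benzene-1,3-diol, via ene-dione 12 (not isolated)
Conditions: Dess–Martin periodinane (1.05 equiv), CH2Cl2, 0 to 23 °C; aq. Na2S2O3
Reagents that add atoms: none
Why: Dess–Martin oxidation of the allylic secondary alcohol should give the cyclohex-4-ene-1,3-dione, which is the keto tautomer of a resorcinol and aromatises by keto–enol tautomerisation under the acetic acid released, erasing both stereocentres.

Step 8
Reactants: 13 2-(3,5-dibromo-2-methoxyphenoxy)benzene-1,3-diol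
Product: 14 2-(3,5-dibromo-2-methoxyphenoxy)-3-methoxyphenol
Conditions: MeI (1.0 equiv), K2CO3 (1.0 equiv), acetone, 23 °C; unreacted 13 recovered and recycled
Reagents that add atoms: iodomethane, CI
Why: Williamson mono-O-methylation with limiting iodomethane; the two hydroxyls of 13 are equivalent by symmetry, so only one mono-ether can form and it should be separable from diol and dimethyl ether.

Step 9
Reactants: 14 2-(3,5-dibromo-2-methoxyphenoxy)-3-methoxyphenol
Product: 15 4,6-dibromo-2-(3,5-dibromo-2-methoxyphenoxy)-3-methoxyphenol (target)
Conditions: N-bromosuccinimide (2.05 equiv), MeCN, 0 °C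
Reagents that add atoms: N-bromosuccinimide, O=C1CCC(=O)N1Br
Why: Electrophilic aromatic bromination directed by the free hydroxyl to its ortho (C3') and para (C5') positions, both reinforced by the C6' methoxy group, while C4' and the dibrominated ring A are much less activated.

**Compound list**

1 | 3,5-dibromosalicylaldehyde | O=Cc1cc(Br)cc(Br)c1O | starting material
2 | 3,5-dibromo-2-methoxybenzaldehyde | COc1c(Br)cc(Br)cc1C=O | intermediate
3 | 3,5-dibromo-2-methoxyphenyl formate | COc1c(Br)cc(Br)cc1OC=O | intermediate
4 | 3,5-dibromo-2-methoxyphenol | COc1c(Br)cc(Br)cc1O | intermediate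
5 | 2-chloro-N-methoxy-N-methylacetamide | CON(C)C(=O)CCl | starting material
6 | 2-(3,5-dibromo-2-methoxyphenoxy)-N-methoxy-N-methylacetamide | CON(C)C(=O)COc1cc(Br)cc(Br)c1OC | intermediate
7 | acrolein | C=CC=O | starting material
8 | 2-(3,5-dibromo-2-methoxyphenoxy)-3-hydroxy-N-methoxy-N-methylpent-4-enamide (racemic diastereomer mixture) | CON(C)C(=O)C(Oc1cc(Br)cc(Br)c1OC)C(O)C=C | intermediate
9 | allylmagnesium bromide | C=CC[Mg]Br | starting material
10 | 4-(3,5-dibromo-2-methoxyphenoxy)-3-hydroxyocta-1,7-dien-5-one (racemic diastereomer mixture) | C=CC(O)C(Oc1cc(Br)cc(Br)c1OC)C(=O)CC=C | intermediate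
11 | 6-(3,5-dibromo-2-methoxyphenoxy)-5-hydroxycyclohex-3-en-1-one (racemic diastereomer mixture) | O=C1CC=CC(O)C1Oc1cc(Br)cc(Br)c1OC | intermediate
12 | 2-(3,5-dibromo-2-methoxyphenoxy)cyclohex-4-ene-1,3-dione | O=C1CC=CC(=O)C1Oc1cc(Br)cc(Br)c1OC | intermediate
13 | 2-(3,5-dibromo-2-methoxyphenoxy)benzene-1,3-diol | COc1c(Br)cc(Br)cc1Oc1c(O)cccc1O | intermediate
14 | 2-(3,5-dibromo-2-methoxyphenoxy)-3-methoxyphenol | COc1c(Br)cc(Br)cc1Oc1c(O)cccc1OC | intermediate
15 | 4,6-dibromo-2-(3,5-dibromo-2-methoxyphenoxy)-3-methoxyphenol | COc1c(Br)cc(Br)cc1Oc1c(O)c(Br)cc(Br)c1OC | target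

**Step count**

Total steps: 9. Longest linear sequence: 9 steps (1 to 15).

**Steps most likely to fail**

Step 6 (ring-closing metathesis). Ruthenium hydrides formed by catalyst decay may move the allylic-alcohol alkene (giving an ethyl ketone) or pull the allyl-ketone alkene into conjugation. Prolonged warming may also eliminate water from the β-hydroxy ketone, so that ring closure is outrun. The fallback masks the hydroxyl before any ruthenium is present. It sets out from 8, which with chlorotriethylsilane and imidazole in CH2Cl2 should give 2-(3,5-dibromo-2-methoxyphenoxy)-N-methoxy-N-methyl-3-(triethylsilyloxy)pent-4-enamide F1. Allylmagnesium bromide at −78 °C should convert it into 4-(3,5-dibromo-2-methoxyphenoxy)-3-(triethylsilyloxy)octa-1,7-dien-5-one F2. The second-generation Grubbs catalyst in dilute CH2Cl2 should close this to 6-(3,5-dibromo-2-methoxyphenoxy)-5-(triethylsilyloxy)cyclohex-3-en-1-one F3. Desilylation with pyridine-buffered HF·pyridine in THF at 0 °C comes back to the route at 11, which is oxidised at once as in step 7.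

Step 7 (oxidation and aromatisation). Elimination of water from the β-hydroxy ketone may run faster than oxidation and aromatise ring B with loss of the C2' oxygen. The freshly formed electron-rich resorcinol may also be attacked by remaining periodinane. The fallback raises the oxidation level before the ring exists. It sets out from 10, which on Dess–Martin oxidation should give 4-(3,5-dibromo-2-methoxyphenoxy)octa-1,7-diene-3,5-dione F4. This is used without storage, since the enolised vinyl diketone can close to a dihydropyranone by oxa-Michael addition. Ring-closing metathesis with the second-generation Grubbs catalyst in dilute CH2Cl2 should deliver ene-dione 12 directly, which tautomerises in the flask, so the fallback comes back to the route at 13. No hydroxyl remains to be eliminated, and the phenol never meets the oxidant.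

Step 4 (aldol addition to acrolein). Conjugate addition to, or polymerisation of, acrolein and fragmentation of the amide enolate (loss of formaldehyde from the N-methoxy group) may compete with 1,2-addition. The fallback uses an ester enolate and installs the Weinreb amide afterwards. It sets out from 4, which with methyl bromoacetate and K2CO3 in acetone should give methyl 2-(3,5-dibromo-2-methoxyphenoxy)acetate F5. Enolisation with LiN(SiMe3)2 in THF at −78 °C and addition to acrolein should give methyl 2-(3,5-dibromo-2-methoxyphenoxy)-3-hydroxypent-4-enoate F6. Treatment with N,O-dimethylhydroxylamine hydrochloride and isopropylmagnesium chloride in THF at −20 °C comes back to the route at 8.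

**Further compounds**

F1 | step 6 | 2-(3,5-dibromo-2-methoxyphenoxy)-N-methoxy-N-methyl-3-(triethylsilyloxy)pent-4-enamide | CC[Si](CC)(CC)OC(C=C)C(Oc1cc(Br)cc(Br)c1OC)C(=O)N(C)OC
F2 | step 6 | 4-(3,5-dibromo-2-methoxyphenoxy)-3-(triethylsilyloxy)octa-1,7-dien-5-one | CC[Si](CC)(CC)OC(C=C)C(Oc1cc(Br)cc(Br)c1OC)C(=O)CC=C
F3 | step 6 | 6-(3,5-dibromo-2-methoxyphenoxy)-5-(triethylsilyloxy)cyclohex-3-en-1-one | CC[Si](CC)(CC)OC1C=CCC(=O)C1Oc1cc(Br)cc(Br)c1OC
F4 | step 7 | 4-(3,5-dibromo-2-methoxyphenoxy)octa-1,7-diene-3,5-dione | C=CC(=O)C(Oc1cc(Br)cc(Br)c1OC)C(=O)CC=C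
F5 | step 4 | methyl 2-(3,5-dibromo-2-methoxyphenoxy)acetate | COC(=O)COc1cc(Br)cc(Br)c1OC
F6 | step 4 | methyl 2-(3,5-dibromo-2-methoxyphenoxy)-3-hydroxypent-4-enoate | COC(=O)C(Oc1cc(Br)cc(Br)c1OC)C(O)C=C
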